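**Retrosynthetic overview**
- The target is reached from diol 27 by oxidation of a 3-hydroxypropyl arm. The acid is carried as a TBS-protected primary alcohol, because an acrylate Michael addition to the cross-conjugated carvone dienolate would run on to a bicyclo[2.2.2]octanone and an ester would not survive t-BuLi.
- The strategy rests on the tropone ring T1–T7. It is cut at T3–T4 and T1–T2: T2/T3 is propyne, and T4=T5–T6–T7≡T1 is the 3-pivaloyloxy-1,4-enyne 22. Its alkene is the enol-ether C=C of the spiro dihydrofuran, its carbinol carbon (CH3, OPiv) becomes T6, and the pivalate migrates to the alkyne carbon that becomes T7.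
- Enyne 22 comes from the 2-acetyl dihydrofuran 18 and methyl propiolate. 18 comes from the spiro 2,3-dihydrofuran 16 (C2 lithiation/acylation), 16 from the homopropargylic alcohol 15 (endo-cycloisomerisation), and 15 from ketone 12 and propargyl bromide.
- Ketone 12 comes from (S)-carvone: hydration of the isopropenyl group, C6 methylation then allylation (allyl trans to the C5 group), hydroboration of the allyl arm, and hydrogenation of the enone from the face opposite the C6 methyl.
- Ring order: cyclohexane (from carvone), then spiro dihydrofuran (step 9), then the seven-membered ring (step 12), which is aromatised to the tropone in step 13.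

Key step: step 12

Remark: tropone carbons are labelled T1 (C–CO2Me), T2 (C–CH3), T3 (C–H), T4 (fusion carbon bearing the furan CH2), T5 (fusion carbon bearing the furan O), T6 (C–CH3), T7 (C=O); cyclohexane carbons keep carvone locants (C1 carbonyl, later spiro carbon; C2 CH–CH3; C5 CH bearing the oxygenated isopropyl group; C6 quaternary carbon); propyne is assumed to be handled as a condensed gas in a sealed vessel.

**Route**

Step 1
Reactants: 1 (S)-carvone
Product: 2 (5S)-5-(2-hydroxypropan-2-yl)-2-methylcyclohex-2-en-1-one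
Conditions: 50% aq. H2SO4, 0 °C → rt
Reagents that add atoms: water, O
Why: Acid-catalysed Markovnikov hydration: the isopropenyl group is protonated to a tertiary cation that water captures, whereas the protonated enone is inert and C5 is not involved, so the configuration of carvone is kept.

Step 2
Reactants: 2 (5S)-5-(2-hydroxypropan-2-yl)-2-methylcyclohex-2-en-1-one
Product: 3 (5S)-2-methyl-5-[2-(triethylsilyloxy)propan-2-yl]cyclohex-2-en-1-one
Conditions: TESCl, imidazole, DMAP (cat.), DMF, 40 °C
Reagents that add atoms: chlorotriethylsilane, CC[Si](Cl)(CC)CC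
Why: Silyl ether protection of the tertiary carbinol (forcing imidazole/DMAP conditions) so that it passes the enolate, organometallic and cationic steps that follow.

Step 3
Reactants: 3 (5S)-2-methyl-5-[2-(triethylsilyloxy)propan-2-yl]cyclohex-2-en-1-one
Product: 5 (5S,6R)-2,6-dimethyl-5-[2-(triethylsilyloxy)propan-2-yl]cyclohex-2-en-1-one (6-methyl trans to the C5 group), via lithium dienolate 4 (not isolated)
Conditions: LiN(i-Pr)2, THF, −78 °C; MeI, −78 → 0 °C
Reagents that add atoms: iodomethane, CI
Why: Kinetic α′-deprotonation gives the cross-conjugated dienolate and enolate alkylation places the methyl on C6 anti to the C5 substituent; this C6 configuration is erased in step 4.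

Step 4
Reactants: 5 (5S,6R)-2,6-dimethyl-5-[2-(triethylsilyloxy)propan-2-yl]cyclohex-2-en-1-one; 6 allyl bromide
Product: 8 (5S,6R)-6-allyl-2,6-dimethyl-5-[2-(triethylsilyloxy)propan-2-yl]cyclohex-2-en-1-one, via lithium dienolate 7 (not isolated)
Conditions: LiN(i-Pr)2, THF, −78 °C; 6, DMPU, −78 °C → rt
Reagents that add atoms: none
Why: Second enolate alkylation: the tetrasubstituted dienolate is allylated on the face anti to the bulky C5 group, which sets the quaternary C6 with the allyl arm trans and the methyl cis to the C5 substituent, as is usual for 6-alkylcarvones.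

Step 5
Reactants: 8 (5S,6R)-6-allyl-2,6-dimethyl-5-[2-(triethylsilyloxy)propan-2-yl]cyclohex-2-en-1-one
Product: 10 (5S,6R)-6-(3-hydroxypropyl)-2,6-dimethyl-5-[2-(triethylsilyloxy)propan-2-yl]cyclohex-2-en-1-one, via B-alkyl-9-BBN adduct 9 (not isolated)
Conditions: 9-BBN, THF, 0 °C → rt; then NaBO3·4H2O, THF/H2O, rt
Reagents that add atoms: sodium perborate (oxygen source), O[B-]1(O)OO[B-](O)(O)OO1.[Na+].[Na+]
Why: Anti-Markovnikov hydroboration–oxidation: 9-BBN adds to the only unhindered electron-rich alkene (the allyl terminus) and spares the hindered electron-poor enone, and perborate oxidises the C–B bond without the nucleophilic epoxidation of the enone that alkaline peroxide would cause.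

Step 6
Reactants: 10 (5S,6R)-6-(3-hydroxypropyl)-2,6-dimethyl-5-[2-(triethylsilyloxy)propan-2-yl]cyclohex-2-en-1-one
Product: 11 (5S,6R)-6-[3-(tert-butyldimethylsilyloxy)propyl]-2,6-dimethyl-5-[2-(triethylsilyloxy)propan-2-yl]cyclohex-2-en-1-one
Conditions: TBSCl, imidazole, CH2Cl2, rt
Reagents that add atoms: tert-butyldimethylsilyl chloride, CC(C)(C)[Si](C)(C)Cl
Why: Silyl ether protection of the primary alcohol, which is the masked carboxylic acid and must withstand t-BuLi, the lithium acetylide and the rhodium step.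

Step 7
Reactants: 11 (5S,6R)-6-[3-(tert-butyldimethylsilyloxy)propyl]-2,6-dimethyl-5-[2-(triethylsilyloxy)propan-2-yl]cyclohex-2-en-1-one
Product: 12 (2R,5S,6R)-6-[3-(tert-butyldimethylsilyloxy)propyl]-2,6-dimethyl-5-[2-(triethylsilyloxy)propan-2-yl]cyclohexan-1-one (2-methyl, 6-methyl and C5 group all cis)
Conditions: H2 (1 atm), Pd/C, EtOAc, rt
Reagents that add atoms: none
Why: Heterogeneous catalytic hydrogenation (syn addition): the enone should bind the catalyst on the face opposite the pseudo-axial C6 methyl, so hydrogen enters C2 from that face and the C2 methyl is pushed cis to the C6 methyl and the C5 group (2R); neutral conditions avoid epimerisation to the more stable trans-2,6-dimethyl ketone.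

Step 8
Reactants: 12 (2R,5S,6R)-6-[3-(tert-butyldimethylsilyloxy)propyl]-2,6-dimethyl-5-[2-(triethylsilyloxy)propan-2-yl]cyclohexan-1-one; 13 propargyl bromide
Product: 15 (1R,2R,5S,6R)-6-[3-(tert-butyldimethylsilyloxy)propyl]-2,6-dimethyl-1-(prop-2-yn-1-yl)-5-[2-(triethylsilyloxy)propan-2-yl]cyclohexan-1-ol, via allenylmagnesium bromide 14 (not isolated)
Conditions: 13, Mg, HgCl2 (cat.), Et2O, 0 °C; then 12, −78 → 0 °C; aq. NH4Cl
Reagents that add atoms: none
Why: Propargylation of a ketone by SE2′ addition of the allenyl Grignard reagent, which is small enough for the hindered carbonyl and adds faster than it enolises; attack on the face opposite the two α-methyl groups puts the propargyl CH2 trans to them and the hydroxyl cis (1R).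

Step 9
Reactants: 15 (1R,2R,5S,6R)-6-[3-(tert-butyldimethylsilyloxy)propyl]-2,6-dimethyl-1-(prop-2-yn-1-yl)-5-[2-(triethylsilyloxy)propan-2-yl]cyclohexan-1-ol
Product: 16 (5R,6R,7S,10R)-6-[3-(tert-butyldimethylsilyloxy)propyl]-6,10-dimethyl-7-[2-(triethylsilyloxy)propan-2-yl]-1-oxaspiro[4.5]dec-2-ene
Conditions: Mo(CO)6 (0.3 equiv), Me3NO (0.3 equiv), Et3N, Et2O, rt
Reagents that add atoms: none
Why: Molybdenum-catalysed alkynol endo-cycloisomerisation: the terminal alkyne is turned into a molybdenum vinylidene whose metal-bound carbon is attacked by the tertiary hydroxyl, and protonolysis releases the 2,3-dihydrofuran without touching the spiro centre.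

Step 10
Reactants: 16 (5R,6R,7S,10R)-6-[3-(tert-butyldimethylsilyloxy)propyl]-6,10-dimethyl-7-[2-(triethylsilyloxy)propan-2-yl]-1-oxaspiro[4.5]dec-2-ene
Product: 18 1-[(5R,6R,7S,10R)-6-[3-(tert-butyldimethylsilyloxy)propyl]-6,10-dimethyl-7-[2-(triethylsilyloxy)propan-2-yl]-1-oxaspiro[4.5]dec-2-en-2-yl]ethan-1-one, via 2-lithio dihydrofuran 17 (not isolated)
Conditions: t-BuLi, THF, −78 → 0 °C; then MeC(O)N(OMe)Me, −78 °C → rt
Reagents that add atoms: N-methoxy-N-methylacetamide, CC(=O)N(C)OC
Why: α-Lithiation of a cyclic enol ether at the vinylic C–H next to oxygen, then acylation with a Weinreb amide whose chelated tetrahedral adduct stops at the methyl ketone.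

Step 11
Reactants: 18 2-acetyl spiro dihydrofuran; 19 methyl propiolate
Product: 22 methyl 4-[(5R,6R,7S,10R)-6-[3-(tert-butyldimethylsilyloxy)propyl]-6,10-dimethyl-7-[2-(triethylsilyloxy)propan-2-yl]-1-oxaspiro[4.5]dec-2-en-2-yl]-4-(pivaloyloxy)pent-2-ynoate (C4 of the pentynoate as a mixture), via lithium methyl propiolate 20 (not isolated), via lithium tertiary alkoxide 21 (not isolated)
Conditions: 19, LiN(SiMe3)2, THF, −78 °C; 18, −78 °C; then PivCl, −78 → 0 °C
Reagents that add atoms: pivaloyl chloride, CC(C)(C)C(Cl)=O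
Why: 1,2-Addition of a lithium acetylide to the ketone followed by O-acylation of the tertiary lithium alkoxide in the same flask; the new carbinol centre (future T6) forms as a mixture, which does not matter because it becomes sp2.

Step 12
Reactants: 22 spiro dihydrofuranyl 3-pivaloyloxy-1,4-enyne; 23 propyne
Product: 24 pivaloyloxy cycloheptatriene (T1 bears CO2Me; T1=T7 with OPiv on T7; T6(CH3)=T5(O); T3H=T2(CH3); T4 sp3 CH as a mixture; cyclohexane and spiro centre as in 16)
Conditions: [Rh(cod)2]BF4 (10 mol %), P(4-CF3C6H4)3 (20 mol %), 23 (5 equiv), CH2Cl2, rt, sealed vessel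
Reagents that add atoms: none
Why: Proposed new method: the cationic monovalent rhodium centre binds the ester-substituted alkyne of 22, the pivaloyloxy group shifts from the carbinol carbon (future T6) to the neighbouring alkyne carbon (future T7) through a cyclic acyloxonium, and the resulting rhodium vinylcarbene at T1 closes onto the enol ether to a rhodacyclohexadiene (Rh–T1 and Rh–T4, T1=T7 and T5=T6); propyne then inserts into the Rh–T4 bond and reductive elimination joins T2 to T1. The closest known reaction is the rhodium-catalysed intermolecular (5+2) cycloaddition of 3-acyloxy-1,4-enynes with terminal alkynes that runs with 1,2-acyloxy migration; what has not been shown is an alkene that is a cyclic enol ether and a fully substituted acyloxy carbon. The seven-membered ring is closed in a two-component (5+2) mode, the last bond (T1–T2) arising by C–C reductive elimination from an eight-membered rhodacycle. The one new stereocentre, T4, is not controlled and is destroyed in step 13. The step needs 1,2- rather than 1,3-acyloxy migration, which the electron-poor ynoate favours, and insertion of propyne with its CH terminus at T4, which is expected because the crowded secondary T4–Rh terminus next to the ring CH2 bonds to the unsubstituted alkyne carbon and leaves the methyl-bearing carbon on rhodium for coupling with T1.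

Step 13
Reactants: 24 pivaloyloxy cycloheptatriene
Product: 26 bis-silyl tropone (tropone ring T1–T7 of the target fused to the spiro dihydrofuran; tertiary OTES; 3-(TBSO)propyl arm on C6), via pivaloyloxytropylium tetrafluoroborate 25 (not isolated)
Conditions: Ph3CBF4 (1.05 equiv), CH2Cl2, 0 °C → rt; then aq. NaHCO3
Reagents that add atoms: none
Why: Hydride abstraction by the trityl cation at the doubly allylic T4–H gives an oxygen-stabilised tropylium ion, and hydrolytic loss of the pivaloyl group on work-up releases the tropone (tropylium route from cycloheptatrienes to tropones); T4 becomes sp2, so its configuration is irrelevant.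

Step 14
Reactants: 26 bis-silyl tropone
Product: 27 diol (target skeleton with CH2CH2CH2OH in place of CH2CH2CO2H and a free tertiary carbinol)
Conditions: HF·pyridine, THF/pyridine, 0 °C → rt
Reagents that add atoms: none
Why: Fluoride-driven cleavage of both silyl ethers through Si–F bond formation under buffered conditions that leave the methyl ester, the tropone and the tertiary carbinol untouched.

Step 15
Reactants: 27 diol
Product: 29 CNP0448476.2 (target), via aldehyde 28 (not isolated)
Conditions: TEMPO (cat.), PhI(OAc)2, MeCN/H2O, rt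
Reagents that add atoms: water, O
Why: Oxoammonium (TEMPO/PhI(OAc)2) oxidation in aqueous acetonitrile takes the primary alcohol through the aldehyde hydrate to the carboxylic acid, while the tertiary alcohol cannot be oxidised and the electron-poor tropone is inert.

**Compound list**
1 | (S)-carvone | CC1=CC[C@@H](CC1=O)C(C)=C | starting material
2 | (5S)-5-(2-hydroxypropan-2-yl)-2-methylcyclohex-2-en-1-one | CC1=CC[C@@H](CC1=O)C(C)(C)O | intermediate
3 | (5S)-2-methyl-5-[2-(triethylsilyloxy)propan-2-yl]cyclohex-2-en-1-one | CC1=CC[C@@H](CC1=O)C(C)(C)O[Si](CC)(CC)CC | intermediate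
4 | lithium dienolate of 3 (C1=C6, O–Li) | CC1=CC[C@@H](C=C1O[Li])C(C)(C)O[Si](CC)(CC)CC | intermediate
5 | (5S,6R)-2,6-dimethyl-5-[2-(triethylsilyloxy)propan-2-yl]cyclohex-2-en-1-one | CC1=CC[C@@H]([C@@H](C)C1=O)C(C)(C)O[Si](CC)(CC)CC | intermediate
6 | allyl bromide | C=CCBr | starting material
7 | lithium dienolate of 5 (C1=C6, O–Li) | CC1=CC[C@@H](C(C)=C1O[Li])C(C)(C)O[Si](CC)(CC)CC | intermediate
8 | (5S,6R)-6-allyl-2,6-dimethyl-5-[2-(triethylsilyloxy)propan-2-yl]cyclohex-2-en-1-one | CC1=CC[C@@H]([C@@](C)(CC=C)C1=O)C(C)(C)O[Si](CC)(CC)CC | intermediate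
9 | B-alkyl-9-borabicyclo[3.3.1]nonane adduct of 8 (boron on the terminal carbon) | CC1=CC[C@@H]([C@@](C)(CCCB2C3CCCC2CCC3)C1=O)C(C)(C)O[Si](CC)(CC)CC | intermediate
10 | (5S,6R)-6-(3-hydroxypropyl)-2,6-dimethyl-5-[2-(triethylsilyloxy)propan-2-yl]cyclohex-2-en-1-one | CC1=CC[C@@H]([C@@](C)(CCCO)C1=O)C(C)(C)O[Si](CC)(CC)CC | intermediate
11 | (5S,6R)-6-[3-(tert-butyldimethylsilyloxy)propyl]-2,6-dimethyl-5-[2-(triethylsilyloxy)propan-2-yl]cyclohex-2-en-1-one | CC1=CC[C@@H]([C@@](C)(CCCO[Si](C)(C)C(C)(C)C)C1=O)C(C)(C)O[Si](CC)(CC)CC | intermediate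
12 | (2R,5S,6R)-6-[3-(tert-butyldimethylsilyloxy)propyl]-2,6-dimethyl-5-[2-(triethylsilyloxy)propan-2-yl]cyclohexan-1-one | O=C1[C@H](C)CC[C@H](C(C)(C)O[Si](CC)(CC)CC)[C@@]1(C)CCCO[Si](C)(C)C(C)(C)C | intermediate
13 | propargyl bromide | C#CCBr | starting material
14 | allenylmagnesium bromide | C=C=C[Mg]Br | intermediate
15 | (1R,2R,5S,6R)-6-[3-(tert-butyldimethylsilyloxy)propyl]-2,6-dimethyl-1-(prop-2-yn-1-yl)-5-[2-(triethylsilyloxy)propan-2-yl]cyclohexan-1-ol | C#CC[C@@]1(O)[C@H](C)CC[C@H](C(C)(C)O[Si](CC)(CC)CC)[C@@]1(C)CCCO[Si](C)(C)C(C)(C)C | intermediate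
16 | (5R,6R,7S,10R)-6-[3-(tert-butyldimethylsilyloxy)propyl]-6,10-dimethyl-7-[2-(triethylsilyloxy)propan-2-yl]-1-oxaspiro[4.5]dec-2-ene | C1=CC[C@@]2(O1)[C@H](C)CC[C@H](C(C)(C)O[Si](CC)(CC)CC)[C@@]2(C)CCCO[Si](C)(C)C(C)(C)C | intermediate
17 | 2-lithio derivative of 16 | [Li]C1=CC[C@@]2(O1)[C@H](C)CC[C@H](C(C)(C)O[Si](CC)(CC)CC)[C@@]2(C)CCCO[Si](C)(C)C(C)(C)C | intermediate
18 | 2-acetyl derivative of 16 | CC(=O)C1=CC[C@@]2(O1)[C@H](C)CC[C@H](C(C)(C)O[Si](CC)(CC)CC)[C@@]2(C)CCCO[Si](C)(C)C(C)(C)C | intermediate
19 | methyl propiolate | C#CC(=O)OC | starting material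
20 | lithium methyl propiolate (methyl 3-lithioprop-2-ynoate) | [Li]C#CC(=O)OC | intermediate
21 | lithium tertiary alkoxide from 18 and 20 (carbinol carbon as a mixture) | COC(=O)C#CC(C)(O[Li])C1=CC[C@@]2(O1)[C@H](C)CC[C@H](C(C)(C)O[Si](CC)(CC)CC)[C@@]2(C)CCCO[Si](C)(C)C(C)(C)C | intermediate
22 | spiro dihydrofuranyl 3-pivaloyloxy-1,4-enyne (carbinol carbon as a mixture); key-step precursor | COC(=O)C#CC(C)(OC(=O)C(C)(C)C)C1=CC[C@@]2(O1)[C@H](C)CC[C@H](C(C)(C)O[Si](CC)(CC)CC)[C@@]2(C)CCCO[Si](C)(C)C(C)(C)C | intermediate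
23 | propyne | CC#C | starting material
24 | pivaloyloxy cycloheptatriene (T4 undefined); key-step product | COC(=O)C1=C(OC(=O)C(C)(C)C)C(C)=C2O[C@]3(CC2C=C1C)[C@H](C)CC[C@H](C(C)(C)O[Si](CC)(CC)CC)[C@@]3(C)CCCO[Si](C)(C)C(C)(C)C | intermediate
25 | pivaloyloxytropylium tetrafluoroborate (drawn as its oxocarbenium form) | COC(=O)C1=C(C)C=C2C[C@@]3([O+]=C2C(C)=C1OC(=O)C(C)(C)C)[C@H](C)CC[C@H](C(C)(C)O[Si](CC)(CC)CC)[C@@]3(C)CCCO[Si](C)(C)C(C)(C)C.F[B-](F)(F)F | intermediate
26 | bis-silyl tropone | COC(=O)c1c(C)cc2c(c(C)c1=O)O[C@]1(C2)[C@H](C)CC[C@H](C(C)(C)O[Si](CC)(CC)CC)[C@@]1(C)CCCO[Si](C)(C)C(C)(C)C | intermediate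
27 | diol tropone (3-hydroxypropyl arm, free tertiary carbinol) | COC(=O)c1c(C)cc2c(c(C)c1=O)O[C@]1(C2)[C@H](C)CC[C@H](C(C)(C)O)[C@@]1(C)CCCO | intermediate
28 | aldehyde from 27 | COC(=O)c1c(C)cc2c(c(C)c1=O)O[C@]1(C2)[C@H](C)CC[C@H](C(C)(C)O)[C@@]1(C)CCC=O | intermediate
29 | CNP0448476.2 | COC(=O)c1c(C)cc2c(c(C)c1=O)O[C@]1(C2)[C@H](C)CC[C@H](C(C)(C)O)[C@@]1(C)CCC(=O)O | target

**Step count**
Total: 15 steps. Longest linear sequence: 15 steps from (S)-carvone.

**Steps most likely to fail, with fallbacks**

1. Step 12 (Proposed new method). What may go wrong: the rhodium carbene may be diverted before propyne is taken up (ionisation or 1,3-shift of the tertiary pivalate, or closure to a five-membered ring), or propyne may insert in the reversed sense and place the methyl on T3. The fallback uses known chemistry, leaves the route at 16 and rejoins it at 26.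
   - The enol ether 16 is formylated at its β-carbon (Vilsmeier–Haack; POCl3, DMF, then aq. NaOAc) to the 3-formyl dihydrofuran F1.
   - Julia–Kocienski olefination (5-(ethylsulfonyl)-1-phenyl-1H-tetrazole, KN(SiMe3)2, DME, −60 °C) should give the (E)-propenyl diene F2, which holds T5=T4–T3=T2 with the methyl already on T2.
   - The three-carbon partner is made from methyl 3-oxopentanoate by diazo transfer (4-acetamidobenzenesulfonyl azide, Et3N) to methyl 2-diazo-3-oxopentanoate F3, then silylation (TBSOTf, Et3N) to the (Z)-silyloxyvinyl diazoacetate F4 (T1, T7, T6).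
   - Decomposition of F4 with Rh2(O2CCMe3)4, a divalent rhodium carboxylate, in the presence of F2 should cyclopropanate the propenyl alkene (the diene terminus remote from oxygen) to the cis-divinylcyclopropane F5.
   - F5 is expected to undergo Cope rearrangement on warming to the cycloheptadiene F6, with T1–T2 and T5–T6 formed. This tandem cyclopropanation/Cope sequence is a formal (4+3) cycloaddition known for silyloxyvinyl diazoacetates and 1-oxygenated dienes.
   - DDQ (2 equiv) should then abstract hydride from the doubly allylic T2–H with loss of the silyl group and dehydrogenate T5–T6, giving tropone 26.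

2. Step 7. What may go wrong: hydrogen may be delivered to the wrong face of C2=C3, or C2 may epimerise on the catalyst towards the more stable trans-2,6-dimethyl arrangement. The fallback leaves at 11 and returns at 12, and separates reduction from the stereo-determining event. Enone 11 is reduced with LiBH(s-Bu)3 (THF, −78 °C; 1,4-hydride addition at the unsubstituted C3) to the lithium enolate F7. F7 is protonated at −78 °C with a hindered phenol (2,6-di-tert-butyl-4-methylphenol); the proton should enter C2 anti to the pseudo-axial C6 methyl and give 12 under kinetic control. Material of the wrong C2 configuration can be returned to F7 with LiN(i-Pr)2, since C2–H is the only α-hydrogen.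

3. Step 11. What may go wrong: acylation of the hindered tertiary alkoxide may be incomplete, and the ynoate may degrade under the basic trapping conditions. The fallback leaves at 18 and returns at 22, and changes the order of bond formation. Ketone 18 is treated with ethynylmagnesium bromide (THF, 0 °C) to give the ester-free tertiary ethynyl carbinol F8. F8 tolerates forcing acylation (PivCl, DMAP, Et3N, CH2Cl2, 40 °C) to the propargylic pivalate F9. Deprotonation of the terminal alkyne (LiN(SiMe3)2, THF, −78 °C) to the lithium acetylide F10 and quench with methyl chloroformate should give 22.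

**Further compounds**
F1 | step 12 | 3-formyl derivative of spiro dihydrofuran 16 | O=CC1=CO[C@]2(C1)[C@H](C)CC[C@H](C(C)(C)O[Si](CC)(CC)CC)[C@@]2(C)CCCO[Si](C)(C)C(C)(C)C
F2 | step 12 | 3-[(E)-prop-1-enyl] derivative of spiro dihydrofuran 16 | C/C=C/C1=CO[C@]2(C1)[C@H](C)CC[C@H](C(C)(C)O[Si](CC)(CC)CC)[C@@]2(C)CCCO[Si](C)(C)C(C)(C)C
F3 | step 12 | methyl 2-diazo-3-oxopentanoate | CCC(=O)C(=[N+]=[N-])C(=O)OC
F4 | step 12 | methyl (Z)-3-(tert-butyldimethylsilyloxy)-2-diazopent-3-enoate | C/C=C(\O[Si](C)(C)C(C)(C)C)C(=[N+]=[N-])C(=O)OC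
F5 | step 12 | cis-divinylcyclopropane from F2 and F4 (cyclopropane stereocentres transient) | COC(=O)C1(C(=CC)O[Si](C)(C)C(C)(C)C)C(C)C1C1=CO[C@]2(C1)[C@H](C)CC[C@H](C(C)(C)O[Si](CC)(CC)CC)[C@@]2(C)CCCO[Si](C)(C)C(C)(C)C
F6 | step 12 | silyloxy cycloheptadiene (T1=T7 with OTBS on T7; T3=T4; T2, T5, T6 sp3 and transient) | COC(=O)C1=C(O[Si](C)(C)C(C)(C)C)C(C)C2O[C@]3(CC2=CC1C)[C@H](C)CC[C@H](C(C)(C)O[Si](CC)(CC)CC)[C@@]3(C)CCCO[Si](C)(C)C(C)(C)C
F7 | step 7 | lithium enolate of ketone 12 (C1=C2, O–Li) | [Li]OC1=C(C)CC[C@H](C(C)(C)O[Si](CC)(CC)CC)[C@@]1(C)CCCO[Si](C)(C)C(C)(C)C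
F8 | step 11 | tertiary ethynyl carbinol from 18 (carbinol carbon as a mixture) | C#CC(C)(O)C1=CC[C@@]2(O1)[C@H](C)CC[C@H](C(C)(C)O[Si](CC)(CC)CC)[C@@]2(C)CCCO[Si](C)(C)C(C)(C)C
F9 | step 11 | pivalate of F8 | C#CC(C)(OC(=O)C(C)(C)C)C1=CC[C@@]2(O1)[C@H](C)CC[C@H](C(C)(C)O[Si](CC)(CC)CC)[C@@]2(C)CCCO[Si](C)(C)C(C)(C)C
F10 | step 11 | lithium acetylide of F9 | [Li]C#CC(C)(OC(=O)C(C)(C)C)C1=CC[C@@]2(O1)[C@H](C)CC[C@H](C(C)(C)O[Si](CC)(CC)CC)[C@@]2(C)CCCO[Si](C)(C)C(C)(C)C
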